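Send a racemic substrate through a single-handed catalyst and count the left-handed product at the set time.

    free catalyst + left-handed substrate ⇌ catalyst intermediate A (K1 = 150 M⁻¹, k1 = 380 M⁻¹ s⁻¹)
    free catalyst + right-handed substrate ⇌ catalyst intermediate B (K2 = 150 M⁻¹, k2 = 170 M⁻¹ s⁻¹)
    partner + catalyst intermediate A → free catalyst + left-handed product (k3 = 16 M⁻¹ s⁻¹)
    partner + catalyst intermediate B → free catalyst + right-handed product (k4 = 5.7 M⁻¹ s⁻¹)
    partner + protic impurity → quenched reagent (k5 = 2.6 M⁻¹ s⁻¹)
    left-handed substrate ⇌ right-handed substrate (k6 = 0.049 s⁻¹)

| flask | left-handed substrate | partner | protic impurity | free catalyst | right-handed substrate | time |
|---|---|---|---|---|---|---|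
| south-west | 13 mM | 2.00 equiv | 0.500 mM | 10 mol% | 13 mM | 15 min |
| south | 13 mM | 2.00 equiv | 1.50 mM | 10 mol% | 13 mM | 15 min |
| west | 13 mM | 2.00 equiv | 4.00 mM | 10 mol% | 13 mM | 15 min |
| east | 13 mM | 2.00 equiv | 12.0 mM | 10 mol% | 13 mM | 15 min |

1. amount of left-handed product at the end, in percent of the left-handed substrate and right-handed substrate together charged for south-west, south, west, east, in this order
2. how that number moves from the first to the last of them (falls, then rises / rises all the way / falls all the way / rises, then falls / hardly changes)

- free catalyst is single-handed; left-handed substrate and right-handed substrate are mirror images of each other, charged as a racemate, each of them at the stated concentration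
- "hardly changes" means that all values lie within two and a half points (for a concentration: within two and a half percent of the largest)
- run time (south-west): 15 min

Partner is charged at 26.0 mM, the same as the two substrates together, and each protic impurity takes one partner away. So the partner left for product is less than the substrate, partner is the limiting reagent, and we reckon total product as the charge less the impurity. What remains is how that product divides.

Two extremes can be solved in the head. With the substrates frozen, left-handed product cannot pass its own charge, 50.0% of the substrate. With instant interconversion, the substrates stay equal; the binding constants are equal too, so [catalyst intermediate A] = [catalyst intermediate B], and left-handed product takes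

73.7% of the turnover.

The flask lies near the instant extreme, as the bound amount at the charge shows:

[catalyst intermediate A] = 0.517 mM

With it, left-handed substrate has a half-life of 0.698 min against product formation, reckoned at the charge, longer than its 0.24 min half-life by interconversion, forward step alone.

Now we put this first answer back. Left-handed substrate leaves faster, and interconversion refills it, so a gap opens. Balancing the two gives each substrate's relative offset from their mean:

gap = 5.44%

Left-handed substrate lies below the mean by this gap and right-handed above it, so the second round gives

71.6%

This is the left-handed share, the part of all product that is left-handed. Multiplying it by the unquenched part of the partner, we commit to 70.2% in south-west and 38.5% in east, falling throughout.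

The forecast reads 69.4%, 67.3%, 60.9%, 38.9%, falls all the way, and holds that “the substrate stays nearly racemic”. It stands below our south-west figure and above our east one.

The simulation gives 69.0%, 67.1%, 61.1%, 40.0%: falls all the way.

In south-west, half of the turnover to left-handed product up to the end was done by 1.15 min, partner stood at 6.69% of its charge at 7.50 min, and at 15.0 min left-handed and right-handed product stood at 69.0% and 26.7%, a left-handed share of 72.1% against our 71.6%. In east, at 15.0 min, partner was down to 0.00717% of its charge with quenched reagent at 11.7 mM; our share times the partner not quenched gives 39.3%, and the flask stands at 40.0%.

(The numbers were drawn at random within sensible limits, and the outcome is calculated.)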